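## The problem

The atom labels used throughout are: ring A (five-membered) is C1 (quaternary, methyl C11), C2, C3, C4 (hydroxyl and isopropyl), C5 (hydrogen); ring B (seven-membered) is C1, C5, C6 (4-hydroxybenzoate), C7=C8 (methyl on C8), C9 (acetate), C10. The target is a trans-fused bicyclo[5.3.0]decene of the daucane type with five stereocentres (1R, 4R, 5S, 6S, 9S); two of them are fully substituted (C1 and the tertiary carbinol C4). The C1 methyl and the C4 hydroxyl lie on one face; the C5 hydrogen, the isopropyl group and both ester oxygens lie on the other. One centre can be made to control the rest: a secondary carbinol at C4 can deliver the C1 methyl, and the angular methyl then directs the C5 proton, the isopropyl group at C4 and an electrophilic oxygen at C6 to the opposite face. C9 is the exception, because a hydride would also arrive anti to the methyl and leave the oxygen on the wrong side, so C9 needs reagent control or an inversion. The tertiary alcohol next to the ring fusion dehydrates easily and the two allylic esters flanking C7=C8 can ionise, eliminate or exchange acyl groups; the acetate, the aroyl ester and the free phenol must therefore come last and see no strong acid, base or reductant. The feature that opens the structure is the unit C9(O)–C8(CH3)=C7: C9 is an aryl methyl ether carbon, C7 an aromatic CH and C8 one extra carbon carrying a methyl group, so rings A and B together are 5-methoxyindan-1-ol (its carbinol carbon is C4) plus one inserted carbon. Birch reduction of that indanol leaves exactly one enol ether double bond (C7=C9) for a carbene and one tetrasubstituted alkene (C1=C5) beside the carbinol for the later methyl delivery.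

## Retrosynthesis

Acyl groups last (27 to 24). The phenol silyl ether of 26, the acetyl C–O bond at C9 (25) and then the C9–H bond are removed, leading to ketone 24. Keeping C9 as a ketone while C6 is esterified tells the two allylic oxygens apart by oxidation level, so a selective acylation of a diol is never needed. The forward reaction must reduce C9 to the 9S carbinol under reagent control.

Aroyl ester (24 to 20 and 23). The ester C–O bond at C6 is cut. Acid 23 is the silyl-protected form of 21, and hydroxy enone 20 has only one acylable hydroxyl because the C4 carbinol is tertiary.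

Oxygen at C6 (20 to 17). The C6–O bond is cut by way of dienol ether 18. The neighbouring choices are worse: allylic oxidation of an isolated C7=C8 alkene has no regiocontrol, and reduction of a C6 ketone would bring hydride from the open face and give the wrong epimer. An electrophilic oxygen enters from that same open face and gives the right one. Enone 17 has one stereocentre and one oxygen fewer; the forward step needs enolisation toward C6 and oxidation at the far end of the diene.

Isopropyl group (17 to 15). The C4–isopropyl bond is cut, and the C9 ketone is taken back to the carbinol of 16 and 15 because the next retro step needs a dissolving metal. Ketone 15 must accept the nucleophile anti to the C1 methyl without enolising at C5.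

Angular methyl (15 to 11). The methyl carbon C11 is first reconnected to C5 (cyclopropyl ketone 13, then carbinol 12) and then removed altogether (bonds C1–C11 and C5–C11), giving allylic alcohol 11. Conjugate addition of a methyl nucleophile to a C4 enone would erase C4 before it has been used. The cyclopropane route instead lets the catalyst-set C4 carbinol place the methyl and only then gives C4 up. The forward steps are hydroxyl-directed cyclopropanation, oxidation, and cleavage of the cyclopropane bond that overlaps with the carbonyl group.

Masking of C9 (11 to 8). The benzyl ether 10 and the carbinol 9 lead back to enone 8. The enone cannot pass through the dissolving-metal step, so it is parked as a benzyl-protected carbinol. The benzyl group is lost in that same step, which makes the detour cost two steps in and one oxidation out.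

Ring expansion (8 to 5 and 6). The bonds C7–C8 and C8–C9 are cut, C8 leaves with its methyl as a carbene derived from 6, and C7–C9 is reconnected to give the six-membered enol ether 5. Closing a seven-membered ring from an open chain would need a long acyclic precursor; this cut leads straight to an arene-derived diene. The forward reaction must choose the enol ether over the C1=C5 alkene and place chloride where it can leave.

Arene (5 to 1). Silyl ether 5 comes from dienol 4, the Birch product of indanol 2, which is the enantioselective reduction product of ketone 1. No C–C bond is made before the key step.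

## Roads not taken

Alternative 1: The cut is at C1–C10 and C5–C6 on a cyclopentenone. Cu(OTf)2 with a chiral N-heterocyclic carbene ligand would add the vinyl group of alane A4 to 3-methylcyclopent-2-enone A2, and the aluminium enolate would be trapped at C5 by the iodoenal A3 to give the aldol adduct A1.
- Merits: the quaternary centre C1 is made by catalysis, C5 and C6 are set in the same operation, the C4 ketone is already in place, and the C6 oxygen arrives with the aldehyde.
- Weak points: A1 is a β-hydroxy ketone open to retro-aldol and dehydration when the isopropyl nucleophile is added. Nothing strong fixes the C6 configuration relative to C5. β-Substituted five-membered enones are the hardest class for this conjugate addition. Ring B must still be closed, presumably between C8 and C9, with C9 set in that closure.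
- Comparison: this road is more convergent, probably shorter, and handles C6 better than the chosen plan. The chosen plan sets against it that no medium ring has to be closed, that ring B appears complete in one step from an arene, and that all stereochemistry is relayed from one dependable ketone reduction.

Alternative 2: The cut is at C5–C1 and C5–C6 at once. Rh2(OAc)4 would convert diazoketone A6 into a carbenoid that adds to the tolyl ring and opens to the cycloheptatriene A5.
- Merits: both rings form in one step from an acyclic precursor, the C8 methyl and the C4 carbonyl are in place, and nothing reaches the bicyclic skeleton faster (enone 8 needs four steps).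
- Weak points: A5 is racemic at C5 unless a chiral dirhodium catalyst is found, and that hydrogen is α to the ketone and allylic in a triene that undergoes hydrogen shifts, so the only stereocentre is labile. C1 is sp2, so the angular methyl must be added to a trienone with regio- and facial control. Three conjugated alkenes must be differentiated to put oxygen at C6 and C9 and keep C7=C8.
- Comparison: the chosen plan is slower to the skeleton, but its product 8 already holds an enone, one isolated alkene and a stereocentre placed to direct the methyl.

Alternative 3: The cut is at both C–O bonds of ring B. Photosensitised singlet oxygen would add across the 1,3-diene A8 to give the endoperoxide A7.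
- Merits: both oxygens enter cis in one step on the face opposite the angular methyl, which is the relationship the target has, and no hydride reduction at C9 is needed.
- Weak points: it presupposes A8, a specific diene isomer that must be made without dehydrating the tertiary alcohol. Ene reactions at the C8 methyl and C10 compete. After O–O cleavage, two secondary allylic hydroxyls on one alkene must be acylated differently. Base can rearrange A7 to a hydroxy enone.
- Comparison: for the C6/C9 relative configuration this road is better than the chosen endgame. The chosen plan sets against it that the two oxygens are differentiated automatically (C6 is esterified while C9 is still a ketone) and that the enone from the key step is used directly. The two are compatible, since enone 17 could serve as an entry to A8.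

Key step: step 4

Assumption: C9 of compounds 9 to 16 is carried as both epimers and written without a descriptor, because this centre is erased by the oxidation in step 12.

Step 1
Reactants: 1 5-methoxyindan-1-one
Product: 2 (S)-5-methoxyindan-1-ol
Conditions: (R)-Me-CBS oxazaborolidine (C18H20BNO, 10 mol%), BH3·SMe2, THF, 0 °C; MeOH
Reagents that add atoms: none
Why: Corey–Bakshi–Shibata reduction of an aryl alkyl ketone; with the aryl ring as the large group the (R)-catalyst should deliver hydride to give the (S)-carbinol, the only stereocentre that is set by a catalyst before ring B exists.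

Step 2
Reactants: 2 (S)-5-methoxyindan-1-ol
Product: 4 (1S)-5-methoxy-2,3,4,7-tetrahydro-1H-inden-1-ol, via lithium alkoxide 3 (not isolated)
Conditions: n-BuLi (1.05 equiv), THF, −78 °C; then Li, NH3(l), t-BuOH, −78 to −33 °C; NH4Cl
Reagents that add atoms: none
Why: Birch reduction; the alkoxide is a poor leaving group and its benzylic carbon is para to the methoxy group, where the radical anion carries little charge, so hydrogenolysis should be suppressed, and the methoxy and alkyl substituents stay on sp2 carbons to give the 1-methoxy-1,4-diene with the tetrasubstituted ring-fusion alkene.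

Step 3
Reactants: 4 (1S)-5-methoxy-2,3,4,7-tetrahydro-1H-inden-1-ol
Product: 5 tert-butyl{[(1S)-5-methoxy-2,3,4,7-tetrahydro-1H-inden-1-yl]oxy}dimethylsilane
Conditions: TBSCl, imidazole, DMF, 0 °C to rt
Reagents that add atoms: tert-butyldimethylsilyl chloride, CC(C)(C)[Si](C)(C)Cl
Why: Standard silylation under non-acidic conditions that leave the enol ether intact; the silyl ether removes the acidic O–H before the organolithium step and shields the neighbouring C1=C5 alkene.

Step 4
Reactants: 5 tert-butyl{[(1S)-5-methoxy-2,3,4,7-tetrahydro-1H-inden-1-yl]oxy}dimethylsilane; 6 1,1-dichloroethane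
Product: 8 (1S)-1-[(tert-butyldimethylsilyl)oxy]-6-methyl-2,3,4,8-tetrahydroazulen-5(1H)-one, via chlorocyclopropane adduct 7 (not isolated)
Conditions: 6 (4 equiv), n-BuLi (3.5 equiv, slow addition), Et2O, −40 to −20 °C; then AgBF4, NaHCO3, acetone/H2O 10:1, 0 °C to rt
Reagents that add atoms: water, O
Why: n-BuLi deprotonates 6 to 1,1-dichloroethyllithium, which loses LiCl, and the chloro(methyl)carbenoid adds in a concerted (2+1) step to the enol ether double bond C7=C9 of 5, forming C7–C8 and C8–C9 and the cyclopropane of 7. AgBF4 then removes chloride while the C7–C9 bond opens in a disrotatory two-electron electrocyclic process pushed by the methoxy oxygen; water adds to the oxygen-stabilised allyl cation at C9 and methanol is lost, giving enone 8. The closest known reaction type is halocarbene addition to the enol ethers of Birch-derived 1-methoxycyclohexa-1,4-dienes and to silyl enol ethers followed by cyclopropyl-to-allyl ring expansion to cyclohept-2-enones, including the chloro(methyl)carbene variant that gives 2-methylcycloalkenones. Ring B is not closed by a cyclisation: the three-membered ring closes by cheletropic addition and the seven-membered ring arises by electrocyclic expansion of the six-membered ring. No stereocentre of the target is made, the cyclopropane centres of 7 are erased and C4 is untouched. The step needs chemoselectivity for the enol ether over C1=C5, which should follow because the enol ether is the most electron-rich alkene while C1=C5 is tetrasubstituted, inductively deactivated by the allylic oxygen and shielded by the silyl group. The direction of opening is fixed by the methoxy group, and only the adduct with chloride over the six-membered ring can open to a cis-cycloheptenyl cation; the methyl group should prefer the less crowded outside position, so this should be the main adduct. The buffered conditions at or below room temperature are chosen to keep the β,γ-unsaturated ketone of 8 from moving into conjugation.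

Step 5
Reactants: 8 (1S)-1-[(tert-butyldimethylsilyl)oxy]-6-methyl-2,3,4,8-tetrahydroazulen-5(1H)-one
Product: 9 (1S)-1-[(tert-butyldimethylsilyl)oxy]-6-methyl-1,2,3,4,5,8-hexahydroazulen-5-ol (both C9 epimers)
Conditions: NaBH4, CeCl3·7H2O, MeOH, −78 °C
Reagents that add atoms: none
Why: Luche 1,2-reduction; it removes the enone that would not survive step 10 and the isomerisation-prone β,γ-unsaturated ketone at once, and the C9 configuration is irrelevant because the carbinol is re-oxidised in step 12.

Step 6
Reactants: 9 (1S)-1-[(tert-butyldimethylsilyl)oxy]-6-methyl-1,2,3,4,5,8-hexahydroazulen-5-ol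
Product: 10 (1S)-5-(benzyloxy)-1-[(tert-butyldimethylsilyl)oxy]-6-methyl-1,2,3,4,5,8-hexahydroazulene
Conditions: NaH, BnBr, Bu4NI (cat.), THF/DMF, 0 °C to rt
Reagents that add atoms: benzyl bromide, BrCc1ccccc1
Why: Williamson etherification; benzyl is chosen because it survives fluoride, zinc carbenoid and periodinane and is then removed by the dissolving metal of step 10 without a step of its own.

Step 7
Reactants: 10 (1S)-5-(benzyloxy)-1-[(tert-butyldimethylsilyl)oxy]-6-methyl-1,2,3,4,5,8-hexahydroazulene
Product: 11 (1S)-5-(benzyloxy)-6-methyl-1,2,3,4,5,8-hexahydroazulen-1-ol
Conditions: Bu4NF, THF, 0 °C to rt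
Reagents that add atoms: none
Why: Fluoride desilylation; no acid is used, so the readily ionised allylic carbinol next to the tetrasubstituted alkene is not exposed to solvolysis.

Step 8
Reactants: 11 (1S)-5-(benzyloxy)-6-methyl-1,2,3,4,5,8-hexahydroazulen-1-ol
Product: 12 C1,C5-methano-bridged C4 alcohol (cyclopropane across C1–C5 with its CH2 group C11 cis to the C4 hydroxyl; C9 benzyl ether)
Conditions: Et2Zn, CH2I2, CH2Cl2, −10 to 0 °C
Reagents that add atoms: diiodomethane, ICI
Why: Hydroxyl-directed Simmons–Smith cyclopropanation (Furukawa reagent); the zinc alkoxide of the C4 carbinol delivers CH2 to its own face of C1=C5, which fixes the configuration of C1, and this directed reaction should outrun the undirected one at the C7=C8 alkene next to the benzyl ether.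

Step 9
Reactants: 12 C1,C5-methano-bridged C4 alcohol
Product: 13 C1,C5-methano-bridged C4 ketone (cyclopropyl ketone; C9 benzyl ether)
Conditions: Dess–Martin periodinane (C13H13IO8), NaHCO3, CH2Cl2, 0 °C to rt
Reagents that add atoms: none
Why: Dess–Martin oxidation under buffered neutral conditions, which avoid the cyclopropylcarbinyl cation rearrangements that acidic oxidants would invite.

Step 10
Reactants: 13 C1,C5-methano-bridged C4 ketone
Product: 15 trans-fused C9-hydroxy C4 ketone (C1 methyl and C5 hydrogen on opposite faces; C7=C8 alkene), via dilithium enolate alkoxide 14 (not isolated)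
Conditions: Li, NH3(l), THF, −78 °C; then solid NH4Cl, −78 °C
Reagents that add atoms: none
Why: Dissolving-metal cleavage of a conjugated cyclopropyl ketone; the C5–C11 bond overlaps with the carbonyl π system and breaks, leaving C11 as the C1 methyl and C4–C5 as an enolate, while the benzyl ether is cleaved to the alkoxide in the same operation, and cold protonation of the enolate is expected from the face opposite the angular methyl to give the trans ring fusion.

Step 11
Reactants: 15 trans-fused C9-hydroxy C4 ketone
Product: 16 C4 isopropyl carbinol (C4 hydroxyl cis to the C1 methyl; free C9 hydroxyl)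
Conditions: i-PrMgCl, anhydrous CeCl3, THF, −78 to −20 °C; aq NH4Cl
Reagents that add atoms: isopropylmagnesium chloride, CC(C)[Mg]Cl
Why: Organocerium 1,2-addition (Imamoto conditions), which suppresses enolisation and β-hydride reduction of the hindered cyclopentanone; the nucleophile should enter from the face of the C5 hydrogen, opposite the angular methyl, so that the hydroxyl ends up cis to the methyl, and one extra equivalent is consumed by the C9 hydroxyl.

Step 12
Reactants: 16 C4 isopropyl carbinol
Product: 17 C9 enone with tertiary C4 carbinol (1R,4R,5R in the atom labels above)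
Conditions: Dess–Martin periodinane (C13H13IO8), NaHCO3, CH2Cl2, 0 °C
Reagents that add atoms: none
Why: Dess–Martin oxidation of the secondary allylic alcohol; the tertiary alcohol cannot be oxidised and both C9 epimers converge on one enone.

Step 13
Reactants: 17 C9 enone with tertiary C4 carbinol
Product: 18 C9 trimethylsilyl dienol ether (C6=C7 and C8=C9) with C4 trimethylsilyl ether
Conditions: Me3SiOTf, Et3N, CH2Cl2, 0 °C to rt
Reagents that add atoms: trimethylsilyl trifluoromethanesulfonate, C[Si](C)(C)OS(=O)(=O)C(F)(F)F
Why: Soft enolisation of an enone to the linearly conjugated dienol ether; removal of a C6 hydrogen is favoured because the C10 hydrogens are neopentyl and the linear diene is the more stable isomer, and the tertiary hydroxyl is silylated at the same time, which keeps it from steering the oxidant in step 14.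

Step 14
Reactants: 18 C9 trimethylsilyl dienol ether
Product: 20 C6-hydroxy C9 enone with tertiary C4 carbinol (1R,4R,5S,6S), via silyl dienol ether 6,7-epoxide 19 (not isolated)
Conditions: dimethyldioxirane, acetone/CH2Cl2, −78 to −40 °C; then Bu4NF, AcOH, THF, 0 °C
Reagents that add atoms: dimethyldioxirane, CC1(C)OO1
Why: Vinylogous Rubottom oxidation; the oxidant should attack the terminal C6=C7 bond, where bonding at C6 leaves a fully delocalised oxyallyl system, from the face opposite the angular methyl, and fluoride then frees the enolate, which opens the epoxide to the γ-hydroxy enone with the C6 oxygen on the side of the C5 hydrogen, and removes the C4 silyl group.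

Step 15
Reactants: 21 4-hydroxybenzoic acid
Product: 23 4-[(tert-butyldimethylsilyl)oxy]benzoic acid, via bis-silylated acid 22 (not isolated)
Conditions: TBSCl (2.3 equiv), imidazole, DMF, rt; then AcOH/THF/H2O, rt
Reagents that add atoms: tert-butyldimethylsilyl chloride, CC(C)(C)[Si](C)(C)Cl
Why: Silylation of phenol and acid followed by selective hydrolysis of the much more labile silyl ester; the aryl silyl ether is the one phenol protecting group that can later be removed without touching an acetate or a benzoate.

Step 16
Reactants: 20 C6-hydroxy C9 enone; 23 4-[(tert-butyldimethylsilyl)oxy]benzoic acid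
Product: 24 C6 4-[(tert-butyldimethylsilyl)oxy]benzoate of the C9 enone
Conditions: EDC·HCl, DMAP, CH2Cl2, 0 °C to rt
Reagents that add atoms: none
Why: Steglich esterification; the secondary C6 hydroxyl is the only acylable one, because the C4 carbinol is tertiary and hindered and C9 is still a ketone.

Step 17
Reactants: 24 C6 4-[(tert-butyldimethylsilyl)oxy]benzoate of the C9 enone
Product: 25 (9S)-C9 allylic alcohol with C6 silyloxybenzoate
Conditions: (R)-Me-CBS oxazaborolidine (C18H20BNO, 50 mol%), catecholborane, toluene/CH2Cl2, −78 °C; MeOH
Reagents that add atoms: none
Why: Corey–Bakshi–Shibata reduction of an α-methyl cycloalkenone, in which the methyl-substituted alkenyl arm acts as the large group, so the (R)-catalyst should give the 9S carbinol; reagent control is used because the substrate alone is expected to take hydride anti to the angular methyl and give the other epimer.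

Step 18
Reactants: 25 (9S)-C9 allylic alcohol with C6 silyloxybenzoate
Product: 26 C9 acetate C6 4-[(tert-butyldimethylsilyl)oxy]benzoate
Conditions: Ac2O, pyridine, DMAP (cat.), CH2Cl2, 0 °C to rt
Reagents that add atoms: acetic anhydride, CC(=O)OC(C)=O
Why: Standard acetylation of the secondary allylic alcohol; the tertiary C4 hydroxyl is too hindered to react under these conditions.

Step 19
Reactants: 26 C9 acetate C6 4-[(tert-butyldimethylsilyl)oxy]benzoate
Product: 27 target (1R,4R,5S,6S,9S)-9-acetoxy-4-hydroxy-4-isopropyl-1,8-dimethylbicyclo[5.3.0]dec-7-en-6-yl 4-hydroxybenzoate (atom labels as above)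
Conditions: Bu4NF, AcOH, THF, 0 °C
Reagents that add atoms: none
Why: Fluoride cleavage of an aryl silyl ether, which is fast at 0 °C; acetic acid protonates the phenoxide at once, so neither ester is cleaved or migrates.

Compound list

1 | 5-methoxyindan-1-one | COc1ccc2c(c1)CCC2=O | starting material
2 | (S)-5-methoxyindan-1-ol | COc1ccc2c(c1)CC[C@@H]2O | intermediate
3 | lithium (S)-5-methoxyindan-1-olate | COc1ccc2c(c1)CC[C@@H]2[O-].[Li+] | intermediate
4 | (1S)-5-methoxy-2,3,4,7-tetrahydro-1H-inden-1-ol | COC1=CCC2=C(C1)CC[C@@H]2O | intermediate
5 | tert-butyl{[(1S)-5-methoxy-2,3,4,7-tetrahydro-1H-inden-1-yl]oxy}dimethylsilane | COC1=CCC2=C(C1)CC[C@@H]2O[Si](C)(C)C(C)(C)C | intermediate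
6 | 1,1-dichloroethane | CC(Cl)Cl | starting material
7 | chlorocyclopropane adduct of 5 (C(Cl)(CH3) bridging C7 and C9; cyclopropane diastereomers) | COC12CC3=C(CC1C2(C)Cl)[C@@H](O[Si](C)(C)C(C)(C)C)CC3 | intermediate
8 | (1S)-1-[(tert-butyldimethylsilyl)oxy]-6-methyl-2,3,4,8-tetrahydroazulen-5(1H)-one | CC1=CCC2=C(CC1=O)CC[C@@H]2O[Si](C)(C)C(C)(C)C | intermediate
9 | (1S)-1-[(tert-butyldimethylsilyl)oxy]-6-methyl-1,2,3,4,5,8-hexahydroazulen-5-ol (C9 epimers) | CC1=CCC2=C(CC1O)CC[C@@H]2O[Si](C)(C)C(C)(C)C | intermediate
10 | (1S)-5-(benzyloxy)-1-[(tert-butyldimethylsilyl)oxy]-6-methyl-1,2,3,4,5,8-hexahydroazulene | CC1=CCC2=C(CC1OCc1ccccc1)CC[C@@H]2O[Si](C)(C)C(C)(C)C | intermediate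
11 | (1S)-5-(benzyloxy)-6-methyl-1,2,3,4,5,8-hexahydroazulen-1-ol | CC1=CCC2=C(CC1OCc1ccccc1)CC[C@@H]2O | intermediate
12 | C1,C5-methano-bridged C4 alcohol, C11 cis to the hydroxyl, C9 benzyl ether | CC1=CC[C@@]23C[C@]2(CC1OCc1ccccc1)CC[C@@H]3O | intermediate
13 | C1,C5-methano-bridged C4 ketone, C9 benzyl ether | CC1=CC[C@@]23C[C@]2(CC1OCc1ccccc1)CCC3=O | intermediate
14 | dilithium C4-enolate C9-alkoxide with C1 methyl | [O-]C1C[C@@]2(C)CCC([O-])=C2CC=C1C.[Li+].[Li+] | intermediate
15 | trans-fused C9-hydroxy C4 ketone | OC1C[C@@]2(C)CCC(=O)[C@@H]2CC=C1C | intermediate
16 | C4 isopropyl carbinol with free C9 hydroxyl | OC1C[C@@]2(C)CC[C@@](O)(C(C)C)[C@@H]2CC=C1C | intermediate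
17 | C9 enone with tertiary C4 carbinol | O=C1C[C@@]2(C)CC[C@@](O)(C(C)C)[C@@H]2CC=C1C | intermediate
18 | C9 trimethylsilyl dienol ether with C4 trimethylsilyl ether | CC1=C(O[Si](C)(C)C)C[C@@]2(C)CC[C@@](O[Si](C)(C)C)(C(C)C)[C@@H]2C=C1 | intermediate
19 | 6,7-epoxide of 18, oxygen on the face of the C5 hydrogen | CC1=C(O[Si](C)(C)C)C[C@@]2(C)CC[C@@](O[Si](C)(C)C)(C(C)C)[C@@H]2[C@H]3O[C@H]31 | intermediate
20 | C6-hydroxy C9 enone with tertiary C4 carbinol | O=C1C[C@@]2(C)CC[C@@](O)(C(C)C)[C@@H]2[C@@H](O)C=C1C | intermediate
21 | 4-hydroxybenzoic acid | OC(=O)c1ccc(O)cc1 | starting material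
22 | tert-butyldimethylsilyl 4-[(tert-butyldimethylsilyl)oxy]benzoate | CC(C)(C)[Si](C)(C)OC(=O)c1ccc(O[Si](C)(C)C(C)(C)C)cc1 | intermediate
23 | 4-[(tert-butyldimethylsilyl)oxy]benzoic acid | CC(C)(C)[Si](C)(C)Oc1ccc(cc1)C(O)=O | intermediate
24 | C6 4-[(tert-butyldimethylsilyl)oxy]benzoate of the C9 enone | O=C1C[C@@]2(C)CC[C@@](O)(C(C)C)[C@@H]2[C@@H](OC(=O)c2ccc(O[Si](C)(C)C(C)(C)C)cc2)C=C1C | intermediate
25 | (9S)-C9 allylic alcohol with C6 silyloxybenzoate | O[C@H]1C[C@@]2(C)CC[C@@](O)(C(C)C)[C@@H]2[C@@H](OC(=O)c2ccc(O[Si](C)(C)C(C)(C)C)cc2)C=C1C | intermediate
26 | C9 acetate C6 4-[(tert-butyldimethylsilyl)oxy]benzoate | CC(=O)O[C@H]1C[C@@]2(C)CC[C@@](O)(C(C)C)[C@@H]2[C@@H](OC(=O)c2ccc(O[Si](C)(C)C(C)(C)C)cc2)C=C1C | intermediate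
27 | (1R,4R,5S,6S,9S)-9-acetoxy-4-hydroxy-4-isopropyl-1,8-dimethylbicyclo[5.3.0]dec-7-en-6-yl 4-hydroxybenzoate (atom labels as above) | CC(=O)O[C@H]1C[C@@]2(C)CC[C@@](O)(C(C)C)[C@@H]2[C@@H](OC(=O)c2ccc(O)cc2)C=C1C | target

Total step count: 19. Longest linear sequence: 18 steps (steps 1 to 14 and 16 to 19); step 15 is a one-step side branch.

Least certain steps

Step 4 (key step). Three things can go wrong:
- the carbenoid can rearrange to vinyl chloride before it meets the alkene, leaving 5 unchanged;
- it can add to the electron-rich C1=C5 alkene;
- the adduct with chloride on the outside cannot open, because it would have to give a trans-cycloheptenyl cation.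

The fallback sets out from 5 and uses dibromocarbene (CHBr3, KOt-Bu, pentane, −20 °C), which cannot rearrange and always places one bromide in the reactive position, to give the dibromocyclopropane adduct F1. AgBF4 with NaHCO3 in wet acetone would open it to the 2-bromo enone F2. The methyl group would then be introduced by Stille coupling (SnMe4, Pd(PPh3)4, CuI, DMF), which is neutral enough for the β,γ-unsaturated ketone, and the route is rejoined at 8. This fallback does not answer the site-selectivity question; a bulkier silyl group on C4 in 5 would.

Step 11. The branched, basic reagent can enolise ketone 15 or reduce it by β-hydride transfer. Enolisation is serious because the ring-fusion centre C5 made in the quench of step 10 is labile in 15, and the cis-fused ketone may be the more stable one. The fallback sets out from 15 and adds isopropenylmagnesium bromide with CeCl3, an sp2 nucleophile that is less basic, smaller and unable to transfer a β-hydride, to give the isopropenyl carbinol F3. Hydrogenation of its 1,1-disubstituted alkene with RhCl(PPh3)3 and H2, which leaves the trisubstituted C7=C8 alkene alone, returns to the route at 16.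

Step 14. The oxidant may prefer the more electron-rich tetrasubstituted enol ether bond C8=C9 and hydroxylate C8 instead of C6. The fallback sets out from 18 and replaces epoxidation by a cycloaddition whose regiochemistry is fixed by the diene termini. Singlet oxygen (O2, 5,10,15,20-tetraphenylporphyrin, light, CH2Cl2, −78 °C) would add across C6 and C9 from the face opposite the angular methyl to give the silyloxy endoperoxide F4. Reduction of the O–O bond with thiourea, collapse of the C9 silyl hemiketal and buffered fluoride would return to the route at 20.

Step 17. The catalyst has to override the substrate, which is expected to take hydride anti to the angular methyl; a mismatched, slow or unselective reduction is the likely failure. The fallback sets out from 24 and accepts substrate control. NaBH4 with CeCl3·7H2O in MeOH would give the 9-epi alcohol F5. Mitsunobu reaction with acetic acid (PPh3, diisopropyl azodicarboxylate, toluene, 0 °C) would then invert C9 and install the acetate in one operation, rejoining the route at 26 and bypassing 25.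

Further compounds

F1 | step 4 | dibromocyclopropane adduct of 5 (CBr2 bridging C7 and C9) | COC12CC3=C(CC1C2(Br)Br)[C@@H](O[Si](C)(C)C(C)(C)C)CC3
F2 | step 4 | (1S)-6-bromo-1-[(tert-butyldimethylsilyl)oxy]-2,3,4,8-tetrahydroazulen-5(1H)-one | BrC1=CCC2=C(CC1=O)CC[C@@H]2O[Si](C)(C)C(C)(C)C
F3 | step 11 | C4 isopropenyl carbinol with free C9 hydroxyl | OC1C[C@@]2(C)CC[C@@](O)(C(C)=C)[C@@H]2CC=C1C
F4 | step 14 | C6,C9-endoperoxide of 18 with C9 and C4 trimethylsilyloxy groups | CC1=C[C@@H]2OO[C@@]1(O[Si](C)(C)C)C[C@@]3(C)CC[C@@](O[Si](C)(C)C)(C(C)C)[C@H]23
F5 | step 17 | (9R)-C9 allylic alcohol with C6 silyloxybenzoate (9-epimer of 25) | O[C@@H]1C[C@@]2(C)CC[C@@](O)(C(C)C)[C@@H]2[C@@H](OC(=O)c2ccc(O[Si](C)(C)C(C)(C)C)cc2)C=C1C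
A1 | alternative 1 | 2,3-trans 2-[(Z)-1-hydroxy-3-iodobut-2-enyl]-3-methyl-3-vinylcyclopentan-1-one | C=C[C@@]1(C)CCC(=O)[C@@H]1[C@@H](O)/C=C(C)\I
A2 | alternative 1 | 3-methylcyclopent-2-en-1-one | CC1=CC(=O)CC1
A3 | alternative 1 | (Z)-3-iodobut-2-enal | O=C/C=C(C)\I
A4 | alternative 1 | dimethyl(vinyl)alane | C=C[Al](C)C
A5 | alternative 2 | 6-methyl-3,8a-dihydroazulen-1(2H)-one | CC1=CC=C2CCC(=O)C2C=C1
A6 | alternative 2 | 1-diazo-4-(4-methylphenyl)butan-2-one | Cc1ccc(CCC(=O)C=[N+]=[N-])cc1
A7 | alternative 3 | C6,C9-endoperoxide with C7=C8 alkene | O3[C@H]1C[C@@]2(C)CC[C@@](O)(C(C)C)[C@@H]2[C@@H](O3)C=C1C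
A8 | alternative 3 | ring-B 1,3-diene (C6=C7 and C8=C9) with C4 isopropyl carbinol | CC1=CC[C@@]2(C)CC[C@@](O)(C(C)C)[C@@H]2C=C1
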